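**Time of reading.** At 30 h each flask holds what its rate has made by then, so I needed a rate law that could carry two short runs to five new recipes.

all flasks: temperature −20 °C
- Sunday's: Z 0.45 M; X 1.8 equiv; E 0.38 mol%; run made earlier
- Monday's: Z 0.60 M; X 1.8 equiv; E 0.38 mol%; run made earlier
- east: Z 0.30 M; X 0.590 equiv; E 1.5 mol%; time 30 h
- west: Z 0.30 M; X 2.70 equiv; E 0.8 mol%; time 30 h
- south-west: Z 0.30 M; X 0.450 equiv; E 0.38 mol%; time 30 h
- south: Z 0.30 M; X 1.80 equiv; E 0.8 mol%; time 30 h
- south-east: Z 0.30 M; X 1.80 equiv; E 0.38 mol%; time 30 h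

- Sunday's (time / h: D / %, Z / %): 0.500: 1.0, 98.1; 1.50: 3.7, 96.1; 3.00: 7.3, 92.9; 4.00: 9.5, 88.9; 6.00: 14.0, 85.1
- Monday's (time / h: D / %, Z / %): 0.500: 0.2, 98.1; 0.833: 2.1, 97.2; 1.50: 5.1, 95.0; 3.00: 9.3, 90.1; 6.00: 17.1, 82.5

(scatter of a reading: 0.5 percentage points)



- the flasks put in order of amount of D, in percent of the Z charged, best first, at 30 h (east / west / south-west / south / south-east)
- the amount of D, in percent of the Z charged of the flask you put first, at 30 h
- the amount of D, in percent of the Z charged of the flask you put last, at 30 h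

**My reckoning.** I took the binding of Z to E as fast and assumed that this bound form is the resting state, so that D forms at a rate κ[X][E], with E counted as charged. With e the equivalents of X, m the loading of E, c the charge of Z and t the time, D per Z charged is e(1 − exp(−κmct)), where the 1 is a plain unit term. Sunday's last reading gave 7.89 L mol⁻¹ h⁻¹ and Monday's 7.30 L mol⁻¹ h⁻¹, so I carried their mean, 7.59 L mol⁻¹ h⁻¹, as κ, the turnover constant. Both runs moved Z, X and E together, so X as the partner, rather than Z, was my assumption.

**Turned round.** East, with X as limiting reagent, has a ceiling of 59.0%. To beat west even at that ceiling, κ would have to lie below 3.42 L mol⁻¹ h⁻¹, about half my value, while my two readings differ by 0.590 L mol⁻¹ h⁻¹. On κ, my law instead carried the reckoned D of west up to the Z charge at 25.4 h, before 30 h. I reckoned south 75.8%, south-east 41.2%, east 37.8% and south-west 10.3%, which put south-east narrowly above east.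

**The forecast.** The forecast gave west > south > east > south-east > south-west, top 65% and low 28%, taking the rate “with X near zero order”. It differed from my reckoning in placing east above south-east, and in its top and low.

**The flasks.** They gave west > south > east > south-east > south-west, top 93.6% and low 13.6%.

    Z + E ⇌ J (K = 48.0 L mol⁻¹, k = 1100 L mol⁻¹ h⁻¹, Ea = 42.0 kJ mol⁻¹, ΔH = −84.0 kJ mol⁻¹)
    X + J → L (k = 12.0 L mol⁻¹ h⁻¹, Ea = 46.0 kJ mol⁻¹)
    L → Q (k = 1400 h⁻¹, Ea = 70.0 kJ mol⁻¹)
    Q → E + D (k = 28.0 h⁻¹, Ea = 70.0 kJ mol⁻¹)
    X + Q → G (k = 0.120 L mol⁻¹ h⁻¹, Ea = 65.0 kJ mol⁻¹)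
    (constants at −20 °C)

South held 77.8% against my 75.8%. One further flask repeated south-west with X raised from 0.450 equiv to 1.80 equiv, for which κ reckons 41.2%. At 30.0 h that flask held 42.5% of D.

Readings and results come from a simulation with made-up constants, noise included.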